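Read each run below from its late end.

| flask | E | Z | J | remark | time |
|---|---|---|---|---|---|
| midnight | 0.50 mM | 0.55 mM | 8.4 µM | run made earlier |  |
| winter | 0.50 mM | 0.55 mM | 13 µM | run made earlier |  |
| summer | 0.25 mM | 0.55 mM | 6 µM | run made earlier |  |
| flask | 0.50 mM | 0.550 mM | 6.0 µM |  | 40 min |

| run | time / min | G / % | D / % |
|---|---|---|---|
| midnight | 2.50 | 22.7 | 77.5 |
| midnight | 6.00 | 21.7 | 77.9 |
| midnight | 15.0 | 24.7 | 77.0 |
| midnight | 30.0 | 24.8 | 78.5 |
| winter | 8.00 | 30.4 | 70.2 |
| winter | 15.0 | 31.1 | 70.8 |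
| winter | 25.0 | 29.4 | 68.8 |
| winter | 30.0 | 29.7 | 68.5 |
| summer | 2.50 | 17.2 | 82.5 |
| summer | 6.00 | 17.4 | 81.9 |
| summer | 15.0 | 18.9 | 81.0 |
| summer | 30.0 | 17.9 | 81.8 |

(scatter of a reading: 1 percentage point)

- share of G in G plus D at 5.0 s
- share of G in G plus D at 40 min
- which of G and D there is more of at 40 min



Take the summer run beside this flask: same cZ and cJ, with half the E. At 30.0 min it reads G 17.9% and D 81.8%, much as at 2.50 min, when the two already summed to 99.7%. So freeze the split: this looks like kinetic control, with G and D formed and then left alone.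

Now call the mean G/D of a run, divided by cJ, the split number 0.0360 µM⁻¹, read here from the midnight run at cZ 0.55 mM. Summer reads 0.0364 µM⁻¹, though winter reads lower at 0.0333 µM⁻¹. With half the E of the midnight run, the summer run still reads close to the midnight number, so expect this flask to end with summer. My reckoning is one multiplication: the midnight number times 6.0 µM gives G/D 0.216, or 17.8% G, with D ahead. Nothing was read before 2.50 min, so the same figure at 5.0 s is an extrapolation.

The forecast says 17.8% at 5.0 s and 17.8% at 40 min, with D ahead: “so G/D is roughly proportional to J”.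

The flask gives 19.0% at 5.0 s and 17.8% at 40 min, with D at 82.2%.

    E + J → J + Q (k = 14000 L mol⁻¹ s⁻¹)
    Z + J + Q → J + G (k = 5.80 × 10⁶ L² mol⁻² s⁻¹)
    Q → D (k = 0.0810 s⁻¹)

Q, formed on the way, has a half-life of 0.143 min towards D and 0.60 min towards G at the charged concentrations: its exit to D is faster by a factor of 4.20. At 40 min this flask holds G/D 0.217, a split number of 0.0361 µM⁻¹, with Z at 83.8% of its charge. The scheme puts cZ beside cJ in G/D, so carry S, scaled by cZ, to a neighbour flask like this one but with Z at 0.14 mM: G/D 0.0549, or 5.20% G. Computed, that flask gives 5.16%.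

(The data were generated by integration for an exercise; noise was put on by code.)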